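Ring B is a phloroglucinol. Oxygen sits on C1, C3 and C5, O1 is the ether to ring A, and C4, flanked by the two hydroxyl carbons, carries the ether oxygen to bromo ring C. This alternating pattern allows ring B to be cut into two three-carbon halves, C2–C1–C6 and C3–C4–C5, each already holding its aryl ether. In step 7 the isopropenyl ether of 2,4,6-trimethoxyphenol is C-acylated twice by the aryloxymalonyl dichloride. The C2–C3 and C5–C6 bonds form, ring B closes and aromatises, and neither hindered diaryl ether needs a cross-coupling. Methyl ethers are the only protection and fall in one final operation.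

Key step: step 7

Assumption: the three starting materials are taken as purchasable. The target is achiral, and the single labile stereocentre of the transient keto acid chloride vanishes on aromatisation.

Step 1
Reactants: 1 2-bromo-1,3-dimethoxybenzene
Product: 3 4-bromo-3,5-dimethoxyphenol, via aryl pinacol boronate 2 (not isolated)
Conditions: [Ir(OMe)(cod)]2 (cat.), dtbpy (cat.), B2pin2 (0.6 equiv), THF, 80 °C (sealed); then 30% H2O2, aq NaOH, 0 °C to rt
Reagents that add atoms: bis(pinacolato)diboron, CC1(C)OB(OC1(C)C)B1OC(C)(C)C(C)(C)O1; hydrogen peroxide, OO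
Why: Sterically controlled iridium-catalysed C–H borylation should select C5–H, the only ring hydrogen with no ortho neighbour, without touching the C–Br bond, and basic peroxide oxidation of the C–B bond then places the hydroxyl on the same carbon.

Step 2
Reactants: 3 4-bromo-3,5-dimethoxyphenol; 4 diethyl chloromalonate
Product: 5 diethyl 2-(4-bromo-3,5-dimethoxyphenoxy)malonate
Conditions: K2CO3, acetone, reflux
Reagents that add atoms: none
Why: Williamson-type SN2 O-alkylation of the phenoxide at the doubly activated carbon of 4 is the standard entry to aryloxymalonates, and the chloride is preferred to the bromide because it does not transfer halogen to the electron-rich ring.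

Step 3
Reactants: 5 diethyl 2-(4-bromo-3,5-dimethoxyphenoxy)malonate
Product: 6 2-(4-bromo-3,5-dimethoxyphenoxy)malonic acid
Conditions: KOH (2.5 equiv), EtOH–H2O, 0 °C to rt; then 1 M HCl, 0 °C; evaporation below 30 °C
Reagents that add atoms: potassium hydroxide, [K+].[OH-]
Why: Ordinary ester saponification, held at or below room temperature and acidified cold so that the aryloxymalonic acid does not decarboxylate, leaves the aryl ethers and the aryl bromide untouched.

Step 4
Reactants: 6 2-(4-bromo-3,5-dimethoxyphenoxy)malonic acid
Product: 7 2-(4-bromo-3,5-dimethoxyphenoxy)propanedioyl dichloride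
Conditions: (COCl)2 (2.5 equiv), DMF (cat.), CH2Cl2, 0 °C to rt; evaporate, strip with toluene, use at once
Reagents that add atoms: oxalyl chloride, O=C(Cl)C(=O)Cl
Why: Acid chloride formation through the catalytic Vilsmeier-type chloroiminium species runs at 0 °C with only gaseous by-products, and stripping with toluene removes excess (COCl)2, which would otherwise acylate the enol ether in step 7.

Step 5
Reactants: 8 2,4,6-trimethoxyphenol
Product: 9 2,4,6-trimethoxyphenyl acetate
Conditions: Ac2O, pyridine, DMAP (cat.), CH2Cl2, rt
Reagents that add atoms: acetic anhydride, CC(=O)OC(C)=O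
Why: DMAP-catalysed O-acetylation of a phenol is reliable even with two ortho methoxy groups.

Step 6
Reactants: 9 2,4,6-trimethoxyphenyl acetate
Product: 10 1,3,5-trimethoxy-2-(prop-1-en-2-yloxy)benzene
Conditions: Cp2TiMe2 (2.2 equiv), toluene, 70 °C, dark; hexane, filtration through basic Al2O3
Reagents that add atoms: dimethyltitanocene Cp2TiMe2, C[Ti+2]C.c1cc[cH-]c1.c1cc[cH-]c1
Why: In the Petasis methylenation Cp2TiMe2 loses methane on heating to Cp2Ti=CH2, which exchanges CH2 for the ester oxygen through an oxatitanacyclobutane (titanium carbene methylenation is established for aryl as well as alkyl esters), and the non-acidic medium and basic alumina preserve the acid-labile enol ether.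

Step 7
Reactants: 7 2-(4-bromo-3,5-dimethoxyphenoxy)propanedioyl dichloride; 10 1,3,5-trimethoxy-2-(prop-1-en-2-yloxy)benzene
Product: 12 2-(4-bromo-3,5-dimethoxyphenoxy)-5-(2,4,6-trimethoxyphenoxy)benzene-1,3-diol, via monoacylated keto acid chloride 11 (not isolated)
Conditions: 2,6-di-tert-butyl-4-methylpyridine (2.5 equiv), CH2Cl2 (high dilution), simultaneous slow addition of 7 and 10, −20 °C to rt, no Lewis acid
Reagents that add atoms: none
Why: Proposed new method: the terminal CH2 of enol ether 10 attacks one COCl group of 7, and the aryloxy-stabilised oxocarbenium ion gives up a methyl proton to the hindered pyridine, which leaves 11 with a fresh enol ether terminus at the former methyl carbon. That carbon attacks the second COCl group in a 6-(enolendo)-exo-trig closure of ring B (should HCl be lost first, the same bond would arise by 6π electrocyclisation of the resulting dienylketene, as at the end of a Danheiser benzannulation), and the 5-aryloxycyclohexene-1,3-dione enolises twice to the resorcinol, so the labile centre of 11 disappears and no stereocentre is created. The closest known reaction type is the Effenberger cyclisation, in which alkyl or silyl enol ethers of ketones and malonyl dichloride give cyclohexane-1,3,5-triones or phloroglucinols; aryl enol ethers and aryloxymalonyl chlorides have not been used in it. Ring closure through the ether oxygen, which leads alkyl enol ethers to pyranones after loss of the alkyl group, is a dead end here because an sp2 aryl carbon cannot be taken off an oxonium oxygen by chloride, so O-acylation stays reversible and only the carbon pathway drains the equilibrium. The step needs acylation at the enol ether carbons in preference to Friedel–Crafts attack by rings A and C (including closure of 7 on its own ring C to a benzofuranone) and to protonation of 10; the absence of any Lewis acid, the low temperature, the high π-nucleophilicity of a 1,1-disubstituted enol ether and a base too hindered to be acylated should secure this. Simultaneous slow addition at high dilution lets each molecule of 11 cyclise before it meets a second enol ether and keeps finished 12 away from fresh acid chloride.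

Step 8
Reactants: 12 2-(4-bromo-3,5-dimethoxyphenoxy)-5-(2,4,6-trimethoxyphenoxy)benzene-1,3-diol
Product: 13 2-[4-(4-bromo-3,5-dihydroxyphenoxy)-3,5-dihydroxyphenoxy]benzene-1,3,5-triol
Conditions: BBr3 (12 equiv), CH2Cl2, −78 °C to rt, Ar; then ice-water, 0 °C
Reagents that add atoms: none
Why: In the BBr3 cleavage of aryl methyl ethers bromide attacks the methyl carbon of each boron-complexed ether, so all five methyl groups should fall, whereas the diaryl ether and C–Br bonds offer no sp3 carbon and persist, and the cold quench under argon limits bromine shift and oxidation.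

Compound list
1 | 2-bromo-1,3-dimethoxybenzene | COc1cccc(OC)c1Br | starting material
2 | 2-(4-bromo-3,5-dimethoxyphenyl)-4,4,5,5-tetramethyl-1,3,2-dioxaborolane | COc1cc(B2OC(C)(C)C(C)(C)O2)cc(OC)c1Br | intermediate
3 | 4-bromo-3,5-dimethoxyphenol | COc1cc(O)cc(OC)c1Br | intermediate
4 | diethyl chloromalonate | CCOC(=O)C(Cl)C(=O)OCC | starting material
5 | diethyl 2-(4-bromo-3,5-dimethoxyphenoxy)malonate | CCOC(=O)C(Oc1cc(OC)c(Br)c(OC)c1)C(=O)OCC | intermediate
6 | 2-(4-bromo-3,5-dimethoxyphenoxy)malonic acid | COc1cc(OC(C(=O)O)C(=O)O)cc(OC)c1Br | intermediate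
7 | 2-(4-bromo-3,5-dimethoxyphenoxy)propanedioyl dichloride | COc1cc(OC(C(=O)Cl)C(=O)Cl)cc(OC)c1Br | intermediate
8 | 2,4,6-trimethoxyphenol | COc1cc(OC)c(O)c(OC)c1 | starting material
9 | 2,4,6-trimethoxyphenyl acetate | COc1cc(OC)c(OC(C)=O)c(OC)c1 | intermediate
10 | 1,3,5-trimethoxy-2-(prop-1-en-2-yloxy)benzene | COc1cc(OC)c(OC(C)=C)c(OC)c1 | intermediate
11 | 2-(4-bromo-3,5-dimethoxyphenoxy)-3-oxo-5-(2,4,6-trimethoxyphenoxy)hex-5-enoyl chloride (racemic, C2 labile, in equilibrium with its conjugated and enol forms) | COc1cc(OC)c(OC(=C)CC(=O)C(Oc2cc(OC)c(Br)c(OC)c2)C(=O)Cl)c(OC)c1 | intermediate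
12 | 2-(4-bromo-3,5-dimethoxyphenoxy)-5-(2,4,6-trimethoxyphenoxy)benzene-1,3-diol | COc1cc(Oc2c(O)cc(Oc3c(OC)cc(OC)cc3OC)cc2O)cc(OC)c1Br | intermediate
13 | 2-[4-(4-bromo-3,5-dihydroxyphenoxy)-3,5-dihydroxyphenoxy]benzene-1,3,5-triol | Oc1cc(O)c(Oc2cc(O)c(Oc3cc(O)c(Br)c(O)c3)c(O)c2)c(O)c1 | target

Total step count: 8. Longest linear sequence: 6 (steps 1, 2, 3, 4, 7, 8).

Steps most likely to fail

Step 7 can go wrong in five ways.
- The annulation may stall after the first acylation, when the enol ether double bond slips into conjugation with the new ketone.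
- Ring A may be expelled as phenoxide by addition–elimination at the vinylogous ester carbon.
- The dichloride may lose HCl to a ketene that is consumed by cycloaddition or dimerisation.
- The electron-rich arenes may be acylated.
- Chains may grow instead of rings.

The fallback uses known chemistry and makes both ethers by copper-mediated C–O coupling. It sets out from 8 and from boronate 2, which is isolated after the borylation half of step 1, and it comes back to the route at 13. Commercial 4-bromo-2,6-dimethoxyphenol is benzylated (BnBr, K2CO3, DMF) to 2-(benzyloxy)-5-bromo-1,3-dimethoxybenzene F1. Ullmann ether coupling of 8 with this bromide (CuI, picolinic acid, K3PO4, DMSO, 100 °C) should give 2-[4-(benzyloxy)-3,5-dimethoxyphenoxy]-1,3,5-trimethoxybenzene F2. Hydrogenolysis (H2, Pd/C, EtOAc) then frees 2,6-dimethoxy-4-(2,4,6-trimethoxyphenoxy)phenol F3. Boronate 2 is cleaved with NaIO4 and NH4OAc in aqueous acetone to (4-bromo-3,5-dimethoxyphenyl)boronic acid F4. Chan–Lam coupling of the phenol with this boronic acid (Cu(OAc)2, pyridine, 4 Å sieves, CH2Cl2, air, rt) leaves the C–Br bond alone and should give 2-[4-(4-bromo-3,5-dimethoxyphenoxy)-3,5-dimethoxyphenoxy]-1,3,5-trimethoxybenzene F5. BBr3 as in step 8 then cleaves its seven methyl ethers to 13.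

Step 4 can fail in three ways. The diacid may decarboxylate. The dichloride may lose HCl to the chlorocarbonyl ketene. One acyl carbon may also attack the activated ortho carbon of ring C in the HCl-rich medium. The fallback avoids protic acid by way of silyl esters. It sets out from 6 and comes back at 7. Treatment of 6 with TBSCl and imidazole in DMF should give bis(tert-butyldimethylsilyl) 2-(4-bromo-3,5-dimethoxyphenoxy)malonate F6. With (COCl)2 and catalytic DMF in CH2Cl2 at 0 °C this passes directly into 7, releasing the silyl chloride instead of HCl.

Step 8 has three risks: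
- Cleavage may stay incomplete.
- HBr set free on quenching may promote migration or loss of bromine on the very electron-rich ring C.
- The free heptaphenol may oxidise in air during isolation.

The fallback purifies a protected derivative instead of the polyphenol. It sets out from 12 and comes back at 13. After BBr3 and a cold quench the crude product is acetylated at once (Ac2O, pyridine). This should give 2-[4-(3,5-diacetoxy-4-bromophenoxy)-3,5-diacetoxyphenoxy]benzene-1,3,5-triyl triacetate F7, which is stable to air and silica, so partly methylated or bromine-shifted material can be removed. Zemplén-type transesterification (K2CO3 cat., degassed MeOH, 0 °C, then acidic resin) releases 13.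

Further compounds
F1 | step 7 | 2-(benzyloxy)-5-bromo-1,3-dimethoxybenzene | COc1cc(Br)cc(OC)c1OCc1ccccc1
F2 | step 7 | 2-[4-(benzyloxy)-3,5-dimethoxyphenoxy]-1,3,5-trimethoxybenzene | COc1cc(OC)c(Oc2cc(OC)c(OCc3ccccc3)c(OC)c2)c(OC)c1
F3 | step 7 | 2,6-dimethoxy-4-(2,4,6-trimethoxyphenoxy)phenol | COc1cc(OC)c(Oc2cc(OC)c(O)c(OC)c2)c(OC)c1
F4 | step 7 | (4-bromo-3,5-dimethoxyphenyl)boronic acid | COc1cc(B(O)O)cc(OC)c1Br
F5 | step 7 | 2-[4-(4-bromo-3,5-dimethoxyphenoxy)-3,5-dimethoxyphenoxy]-1,3,5-trimethoxybenzene | COc1cc(OC)c(Oc2cc(OC)c(Oc3cc(OC)c(Br)c(OC)c3)c(OC)c2)c(OC)c1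
F6 | step 4 | bis(tert-butyldimethylsilyl) 2-(4-bromo-3,5-dimethoxyphenoxy)malonate | COc1cc(OC(C(=O)O[Si](C)(C)C(C)(C)C)C(=O)O[Si](C)(C)C(C)(C)C)cc(OC)c1Br
F7 | step 8 | 2-[4-(3,5-diacetoxy-4-bromophenoxy)-3,5-diacetoxyphenoxy]benzene-1,3,5-triyl triacetate | CC(=O)Oc1cc(OC(C)=O)c(Oc2cc(OC(C)=O)c(Oc3cc(OC(C)=O)c(Br)c(OC(C)=O)c3)c(OC(C)=O)c2)c(OC(C)=O)c1
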